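**Retrosynthetic overview**
1. From the bought pieces: coumarin 1 → 3-bromocoumarin 2 → lactol 3, opened by aryl Grignard 5 (from 4, adduct 6) to the bromo allylic alcohol 7. The lactone fixes the alkene geometry and releases the ring-A phenol.
2. Aldol disconnection of the chalcone: 8 + 9 ⇒ bromochalcone 10, converted in the flask to boronate 11.
3. Cα–C3′ disconnection (the bond that phenol coupling of two isoliquiritigenin-type units makes in nature): 7 + 11 ⇒ acyclic triaryl allylic alcohol 12.
4. Key disconnection O1–C2, closed as in the presumed biosynthesis: 12 − H2O ⇒ vinylogous para-quinone methide 13, whose ring-A phenol adds to C2 under a chiral phosphoric acid ⇒ 14.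
5. Ring order: the four benzene rings are bought; the pyran ring is the only ring formed, in the last step, and that step sets C2.

Assumption: [C@H] in the given SMILES is (S) at C2 of the 2H-chromene (CIP order O1 > C3 > 4-hydroxyphenyl > H), and 1, 4, 8 and 9 are taken as cheap catalogue chemicals.

**Step 1**
Reactants: 1 7-hydroxy-2H-chromen-2-one (umbelliferone)
Product: 2 3-bromo-7-hydroxy-2H-chromen-2-one
Conditions: Br2 (1.0 equiv), AcOH, 20 °C
Reagents that add atoms: bromine, BrBr
Why: Electrophilic bromination by addition–elimination goes first at C3 of a 7-hydroxycoumarin, the carbon that is β to the electron-rich ring and α to the lactone carbonyl.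

**Step 2**
Reactants: 2 3-bromo-7-hydroxy-2H-chromen-2-one
Product: 3 3-bromo-2H-chromene-2,7-diol (racemic lactol, ring-chain tautomer of (2E)-2-bromo-3-(2,4-dihydroxyphenyl)prop-2-enal)
Conditions: i-Bu2AlH (2.4 equiv), THF, −78 °C; aq. potassium sodium tartrate
Reagents that add atoms: none
Why: Half-reduction of a lactone to the lactol with i-Bu2AlH, the tetrahedral aluminium hemiacetal surviving at −78 °C until work-up and one extra equivalent being consumed by the phenol.

**Step 3**
Reactants: 3 3-bromo-2H-chromene-2,7-diol; 4 (4-bromophenoxy)trimethylsilane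
Product: 7 (2E)-2-bromo-3-(2,4-dihydroxyphenyl)-1-(4-hydroxyphenyl)prop-2-en-1-ol (racemic), via aryl Grignard reagent 5 (not isolated), via silyl ether adduct 6 (not isolated)
Conditions: 4, Mg, THF, 40 °C; then 3 (5: 3.3 equiv), THF, −78 → 0 °C; H2O (pH 7); K2CO3 (cat.), MeOH, 0 °C
Reagents that add atoms: none
Why: Grignard 1,2-addition to the open (enal) form of the lactol gives the allylic alcohol with the ring-A aryl and the carbinol carbon cis on the alkene (geometry inherited from the coumarin), excess reagent acting as base for the two OH groups, and the new carbinol centre is racemic on purpose because step 6 erases it.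

**Step 4**
Reactants: 8 3-bromo-4-hydroxybenzaldehyde; 9 1-(2,4-dihydroxyphenyl)ethan-1-one
Product: 10 (2E)-3-(3-bromo-4-hydroxyphenyl)-1-(2,4-dihydroxyphenyl)prop-2-en-1-one
Conditions: HCl (g), EtOAc, 0 → 20 °C
Reagents that add atoms: none
Why: Acid-catalysed Claisen–Schmidt aldol condensation, which tolerates free phenols and gives the (E)-enone under thermodynamic control.

**Step 5**
Reactants: 10 (2E)-3-(3-bromo-4-hydroxyphenyl)-1-(2,4-dihydroxyphenyl)prop-2-en-1-one; 7 (2E)-2-bromo-3-(2,4-dihydroxyphenyl)-1-(4-hydroxyphenyl)prop-2-en-1-ol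
Product: 12 (2E)-1-(2,4-dihydroxyphenyl)-3-{3-[(1Z)-1-(2,4-dihydroxyphenyl)-3-hydroxy-3-(4-hydroxyphenyl)prop-1-en-2-yl]-4-hydroxyphenyl}prop-2-en-1-one (racemic carbinol), via aryl boronate 11 (not isolated)
Conditions: 10 (1.3 equiv), B2pin2, Pd(dppf)Cl2 (5 mol %), KOAc, 1,4-dioxane, 85 °C; then 7, Pd(OAc)2/SPhos (5 mol %), K3PO4, H2O, 45 °C; work-up at pH 7
Reagents that add atoms: none
Why: Miyaura borylation followed in the same pot by Suzuki–Miyaura coupling of the aryl boronate with the vinyl bromide joins the two C6–C3–C6 halves at Cα–C3′ with retention of alkene geometry (the ring-A aryl stays cis to the carbinol carbon), and the mild base leaves the allylic alcohol un-ionised.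

**Step 6**
Reactants: 12 (2E)-1-(2,4-dihydroxyphenyl)-3-{3-[(1Z)-1-(2,4-dihydroxyphenyl)-3-hydroxy-3-(4-hydroxyphenyl)prop-1-en-2-yl]-4-hydroxyphenyl}prop-2-en-1-one
Product: 14 (2E)-1-(2,4-dihydroxyphenyl)-3-{4-hydroxy-3-[(2S)-7-hydroxy-2-(4-hydroxyphenyl)-2H-chromen-3-yl]phenyl}prop-2-en-1-one, via quinone methide 13 (not isolated)
Conditions: (R)-3,3′-bis(2,4,6-triisopropylphenyl)-1,1′-binaphthyl-2,2′-diyl hydrogen phosphate [(R)-TRIP] (10 mol %), 4 Å molecular sieves, CH2Cl2/EtOAc 3:1 (0.01 M), −30 °C, dark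
Reagents that add atoms: none
Why: Proposed new method: the chiral phosphoric acid protonates the doubly activated allylic alcohol of 12, water leaves and the vinylogous para-quinone methide 13 forms as a hydrogen-bonded ion pair with the chiral phosphate, which also holds the ring-A phenol so that this oxygen adds to C2 on one face (6-exo oxa-conjugate addition, the O1–C2 closure of the presumed biosynthesis) and sets the (S) centre while the racemic carbinol is erased on ionisation; the closest known reactions are chiral phosphoric acid-catalysed 1,6-additions to para-quinone methides made in situ from para-hydroxybenzyl alcohols and chiral Brønsted acid-catalysed intramolecular allylic substitution of 2-(3-hydroxyalk-1-enyl)phenols to 2H-chromenes, and the mirror-image acid is used if the (R) chromene proves to be favoured.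

**Compound list**
1 | 7-hydroxy-2H-chromen-2-one (umbelliferone) | O=c1ccc2ccc(O)cc2o1 | starting material
2 | 3-bromo-7-hydroxy-2H-chromen-2-one | O=c1oc2cc(O)ccc2cc1Br | intermediate
3 | 3-bromo-2H-chromene-2,7-diol (racemic lactol) | OC1Oc2cc(O)ccc2C=C1Br | intermediate
4 | (4-bromophenoxy)trimethylsilane | C[Si](C)(C)Oc1ccc(Br)cc1 | starting material
5 | [4-(trimethylsilyloxy)phenyl]magnesium bromide (formed in the flask) | C[Si](C)(C)Oc1ccc([Mg]Br)cc1 | intermediate
6 | (2E)-2-bromo-3-(2,4-dihydroxyphenyl)-1-[4-(trimethylsilyloxy)phenyl]prop-2-en-1-ol (racemic, formed in the flask) | C[Si](C)(C)Oc1ccc(cc1)C(O)/C(Br)=C\c1ccc(O)cc1O | intermediate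
7 | (2E)-2-bromo-3-(2,4-dihydroxyphenyl)-1-(4-hydroxyphenyl)prop-2-en-1-ol (racemic) | OC(c1ccc(O)cc1)/C(Br)=C\c1ccc(O)cc1O | intermediate
8 | 3-bromo-4-hydroxybenzaldehyde | O=Cc1ccc(O)c(Br)c1 | starting material
9 | 1-(2,4-dihydroxyphenyl)ethan-1-one | CC(=O)c1ccc(O)cc1O | starting material
10 | (2E)-3-(3-bromo-4-hydroxyphenyl)-1-(2,4-dihydroxyphenyl)prop-2-en-1-one | O=C(/C=C/c1ccc(O)c(Br)c1)c1ccc(O)cc1O | intermediate
11 | (2E)-1-(2,4-dihydroxyphenyl)-3-[4-hydroxy-3-(4,4,5,5-tetramethyl-1,3,2-dioxaborolan-2-yl)phenyl]prop-2-en-1-one (formed in the flask) | O=C(/C=C/c1ccc(O)c(c1)B1OC(C)(C)C(C)(C)O1)c1ccc(O)cc1O | intermediate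
12 | (2E)-1-(2,4-dihydroxyphenyl)-3-{3-[(1Z)-1-(2,4-dihydroxyphenyl)-3-hydroxy-3-(4-hydroxyphenyl)prop-1-en-2-yl]-4-hydroxyphenyl}prop-2-en-1-one (racemic carbinol) | O=C(/C=C/c1ccc(O)c(c1)/C(=C/c1ccc(O)cc1O)C(O)c1ccc(O)cc1)c1ccc(O)cc1O | intermediate
13 | 4-{(2E)-3-(2,4-dihydroxyphenyl)-2-[5-((1E)-3-(2,4-dihydroxyphenyl)-3-oxoprop-1-en-1-yl)-2-hydroxyphenyl]prop-2-en-1-ylidene}cyclohexa-2,5-dien-1-one (vinylogous para-quinone methide, formed in the flask) | O=C1C=CC(=C/C(=C\c2ccc(O)cc2O)c2cc(/C=C/C(=O)c3ccc(O)cc3O)ccc2O)C=C1 | intermediate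
14 | (2E)-1-(2,4-dihydroxyphenyl)-3-{4-hydroxy-3-[(2S)-7-hydroxy-2-(4-hydroxyphenyl)-2H-chromen-3-yl]phenyl}prop-2-en-1-one | O=C(/C=C/c1ccc(O)c(C2=Cc3ccc(O)cc3O[C@H]2c2ccc(O)cc2)c1)c1ccc(O)cc1O | target

**Step count and risks**
Total: 6 steps. Longest linear sequence: 5 steps (1 → 2 → 3 → 7 → 12 → 14).

Step 6 is the most likely to fail. Three things can go wrong:
- The enantioselectivity of the ion-pair closure is untested on this substrate.
- The 2-hydroxyl of the central ring can close onto C2 instead, giving a 3-benzylidene-2,3-dihydrobenzofuran. This isomer should be a reversible kinetic trap, because that more acidic phenol is the better leaving group.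
- The product is a para-hydroxybenzylic allylic aryl ether and can racemise through 13 with acid, base or light, which is why nothing follows this step.

Fallback for step 6, setting out from 12 and coming back at 14: 12 is cyclised with an achiral acid (diphenyl phosphate, CH2Cl2/EtOAc, 0 °C) through 13 to the racemic 2H-chromene F1. Chromatography on a chiral stationary phase separates 14 from its (R)-enantiomer F2. F2 is returned to F1 by the same achiral acid, which reopens the pyran ring to 13, and is recycled.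

Step 5 is the second risk. The borylation of an unprotected bromophenol chalcone may stall or lose bromine. The coupling also runs on a polyphenolic vinyl bromide whose product 12 can cyclise early, so any racemic chromene must be removed from 12 before step 6.

Fallback for step 5, setting out from 7 (with 8 and 9) and coming back at 12: 8 is borylated alone (B2pin2, Pd(dppf)Cl2, KOAc) to 4-hydroxy-3-(4,4,5,5-tetramethyl-1,3,2-dioxaborolan-2-yl)benzaldehyde F3. F3 is coupled with 7 (Pd(OAc)2/SPhos, K3PO4) to 3-[(1Z)-1-(2,4-dihydroxyphenyl)-3-hydroxy-3-(4-hydroxyphenyl)prop-1-en-2-yl]-4-hydroxybenzaldehyde F4. The chalcone is then built by base-mediated Claisen–Schmidt condensation of F4 with 9 (KOH, EtOH/H2O, 20 °C), where the allylic alcohol is inert, to give 12.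

Step 2 is the third risk. The aluminium phenoxide formed first deactivates the lactone, and forcing the reduction can run past the lactol.

Fallback for step 2, setting out from 2 and coming back at 3: excess i-Bu2AlH at 0 °C reduces the lactone fully to 4-[(1E)-2-bromo-3-hydroxyprop-1-en-1-yl]benzene-1,3-diol F5. MnO2 (CH2Cl2/acetone, 20 °C) oxidises only the allylic alcohol to the aldehyde, which closes to lactol 3.

**Further compounds**
F1 | step 6 | racemic (2E)-1-(2,4-dihydroxyphenyl)-3-{4-hydroxy-3-[7-hydroxy-2-(4-hydroxyphenyl)-2H-chromen-3-yl]phenyl}prop-2-en-1-one | O=C(/C=C/c1ccc(O)c(C2=Cc3ccc(O)cc3OC2c2ccc(O)cc2)c1)c1ccc(O)cc1O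
F2 | step 6 | (2E)-1-(2,4-dihydroxyphenyl)-3-{4-hydroxy-3-[(2R)-7-hydroxy-2-(4-hydroxyphenyl)-2H-chromen-3-yl]phenyl}prop-2-en-1-one | O=C(/C=C/c1ccc(O)c(C2=Cc3ccc(O)cc3O[C@@H]2c2ccc(O)cc2)c1)c1ccc(O)cc1O
F3 | step 5 | 4-hydroxy-3-(4,4,5,5-tetramethyl-1,3,2-dioxaborolan-2-yl)benzaldehyde | O=Cc1ccc(O)c(c1)B1OC(C)(C)C(C)(C)O1
F4 | step 5 | 3-[(1Z)-1-(2,4-dihydroxyphenyl)-3-hydroxy-3-(4-hydroxyphenyl)prop-1-en-2-yl]-4-hydroxybenzaldehyde (racemic carbinol) | O=Cc1ccc(O)c(c1)/C(=C/c1ccc(O)cc1O)C(O)c1ccc(O)cc1
F5 | step 2 | 4-[(1E)-2-bromo-3-hydroxyprop-1-en-1-yl]benzene-1,3-diol | OC/C(Br)=C\c1ccc(O)cc1O
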